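**Retrosynthetic overview**
1. The target is cut across the cyclohexene into unprotected morachalcone A (dienophile) and an unprotected (E)-3-methylbuta-1,3-dienyl 2-arylbenzofuran (diene); one enzyme-catalysed exo [4+2] cycloaddition makes the ring and all three stereocentres in the last step.
2. The diene comes from Suzuki coupling of 5-bromomoracin M with an (E)-3-methylbuta-1,3-dienyl boronate (enyne hydroboration).
3. 5-Bromomoracin M comes from its trimethyl ether, which is made by oxidative cyclisation of a 2-hydroxystilbene (the laboratory copy of stilbene → 2-arylbenzofuran); the stilbene comes from a Horner–Wadsworth–Emmons reaction.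
4. Morachalcone A comes from Claisen–Schmidt condensation of 3-prenyl-2,4-dihydroxyacetophenone with bis-MOM 2,4-dihydroxybenzaldehyde, then MOM removal.
5. Ring order: furan ring of the benzofuran first (step 6), cyclohexene last (step 10).

Assumption: MaDA-3, the exo-selective FAD-containing Diels–Alderase of Morus alba, is made by routine heterologous expression in insect cells and is counted as a catalyst, not as a step; all seven starting materials are taken as catalogue chemicals.

**Route**

Step 1
Reactants: 1 1-(2,4-dihydroxyphenyl)ethan-1-one (2,4-dihydroxyacetophenone); 2 1-bromo-3-methylbut-2-ene (prenyl bromide)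
Product: 3 1-[2,4-dihydroxy-3-(3-methylbut-2-en-1-yl)phenyl]ethan-1-one
Conditions: KOH (10% aq), 0 °C → rt, 4 h; acidify, chromatography
Reagents that add atoms: none
Why: Nuclear (C-)prenylation of a resorcinol dianion, in which the ambident phenoxide in water alkylates by SN2 at C3, the carbon activated by both oxygens; the 5-prenyl and O-prenyl by-products are removed by chromatography and the modest yield is accepted because both reactants are bulk chemicals.

Step 2
Reactants: 4 2,4-dihydroxybenzaldehyde
Product: 5 2,4-bis(methoxymethoxy)benzaldehyde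
Conditions: NaH (2.4 equiv), MOMCl (2.4 equiv), DMF, 0 °C → rt
Reagents that add atoms: chloromethyl methyl ether (MOMCl), COCCl
Why: Williamson ether synthesis in which both phenoxides, including the hydrogen-bonded 2-OH once deprotonated by NaH, are alkylated, so the aldehyde carries no acidic OH and stays a competent electrophile for the aldol step.

Step 3
Reactants: 3 1-[2,4-dihydroxy-3-(3-methylbut-2-en-1-yl)phenyl]ethan-1-one; 5 2,4-bis(methoxymethoxy)benzaldehyde
Product: 6 (2E)-3-[2,4-bis(methoxymethoxy)phenyl]-1-[2,4-dihydroxy-3-(3-methylbut-2-en-1-yl)phenyl]prop-2-en-1-one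
Conditions: KOH (50% aq, 10 equiv), EtOH, rt, 48 h; then 1 M HCl to pH 5 at 0 °C
Reagents that add atoms: none
Why: Claisen–Schmidt condensation (crossed aldol with E1cB dehydration), in which only ketone 3 can enolise, aldehyde 5 has no free phenol to deactivate it, the two phenoxides of 3 only slow enolate formation (hence excess KOH), and the conjugated enone forms as the favoured E-isomer.

Step 4
Reactants: 6 (2E)-3-[2,4-bis(methoxymethoxy)phenyl]-1-[2,4-dihydroxy-3-(3-methylbut-2-en-1-yl)phenyl]prop-2-en-1-one
Product: 7 morachalcone A, (2E)-1-[2,4-dihydroxy-3-(3-methylbut-2-en-1-yl)phenyl]-3-(2,4-dihydroxyphenyl)prop-2-en-1-one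
Conditions: 3 M aq HCl, MeOH, 45 °C, 2 h
Reagents that add atoms: none
Why: Acid-catalysed acetal cleavage (MOM removal by transacetalisation to methanol), which is much faster than acid cyclisation of the prenyl group onto a phenol or closure of the 2′-hydroxychalcone to a flavanone, so the E-enone and the prenyl chain are kept.

Step 5
Reactants: 8 5-bromo-2-hydroxy-4-methoxybenzaldehyde; 9 diethyl [(3,5-dimethoxyphenyl)methyl]phosphonate
Product: 10 4-bromo-2-[(E)-2-(3,5-dimethoxyphenyl)ethenyl]-5-methoxyphenol
Conditions: KOtBu (3.0 equiv), DMF, 0 °C → 50 °C; aq NH4Cl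
Reagents that add atoms: none
Why: Horner–Wadsworth–Emmons olefination, in which the benzylic phosphonate carbanion adds to the aldehyde even though it is present as its phenoxide (hence excess base and gentle warming), and reversible addition followed by phosphate elimination gives the E-stilbene.

Step 6
Reactants: 10 4-bromo-2-[(E)-2-(3,5-dimethoxyphenyl)ethenyl]-5-methoxyphenol
Product: 11 5-bromo-2-(3,5-dimethoxyphenyl)-6-methoxy-1-benzofuran
Conditions: PhI(OAc)2 (1.1 equiv), MeCN, rt, 2 h
Reagents that add atoms: none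
Why: Hypervalent-iodine oxidative cyclisation of a 2-hydroxystilbene, the laboratory counterpart of the stilbene → 2-arylbenzofuran step presumed for the moracins, in which trivalent iodine activates the alkene, the phenol oxygen closes 5-endo onto the carbon benzylic to the dimethoxyphenyl ring, and loss of PhI and a proton aromatises the furan; the other oxygens are methyl ethers so only this phenol reacts.

Step 7
Reactants: 11 5-bromo-2-(3,5-dimethoxyphenyl)-6-methoxy-1-benzofuran
Product: 12 5-(5-bromo-6-hydroxy-1-benzofuran-2-yl)benzene-1,3-diol (5-bromomoracin M)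
Conditions: BBr3 (6 equiv), CH2Cl2, −78 °C → rt; MeOH/H2O quench at 0 °C
Reagents that add atoms: none
Why: Lewis-acid ether cleavage (BBr3 demethylation), in which boron binds each methoxy oxygen and bromide removes the methyl group by SN2; the aryl bromide and the benzofuran are inert, and the step is placed before the acid-sensitive diene is introduced.

Step 8
Reactants: 13 2-methylbut-1-en-3-yne; 14 pinacolborane (4,4,5,5-tetramethyl-1,3,2-dioxaborolane)
Product: 15 4,4,5,5-tetramethyl-2-[(1E)-3-methylbuta-1,3-dien-1-yl]-1,3,2-dioxaborolane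
Conditions: Cp2Zr(H)Cl (5 mol %), Et3N (10 mol %), neat, sealed tube, 60 °C, 16 h
Reagents that add atoms: none
Why: Zirconium-catalysed hydroboration of a terminal alkyne (hydrozirconation then Zr–B exchange), a syn anti-Markovnikov addition that gives only the E-alkenylboronate and leaves the 1,1-disubstituted alkene untouched.

Step 9
Reactants: 12 5-(5-bromo-6-hydroxy-1-benzofuran-2-yl)benzene-1,3-diol; 15 4,4,5,5-tetramethyl-2-[(1E)-3-methylbuta-1,3-dien-1-yl]-1,3,2-dioxaborolane
Product: 16 5-{6-hydroxy-5-[(1E)-3-methylbuta-1,3-dien-1-yl]-1-benzofuran-2-yl}benzene-1,3-diol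
Conditions: Pd(OAc)2 (5 mol %), SPhos (2-dicyclohexylphosphino-2′,6′-dimethoxybiphenyl, 10 mol %), K3PO4 (4 equiv), 1,4-dioxane/H2O 4:1, degassed, 60 °C; work-up at pH 6, used within hours
Reagents that add atoms: none
Why: Suzuki–Miyaura cross-coupling, in which the electron-rich biarylphosphine lets zerovalent palladium insert into the C–Br bond of the phenoxide-rich arene, transmetalation and reductive elimination go with retention so the E-geometry of 15 is carried into 16, and free phenols are tolerated so no protecting group is needed.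

Step 10
Reactants: 7 morachalcone A; 16 5-{6-hydroxy-5-[(1E)-3-methylbuta-1,3-dien-1-yl]-1-benzofuran-2-yl}benzene-1,3-diol
Product: 17 [(1R,2R,6S)-6-(2,4-dihydroxyphenyl)-2-[2-(3,5-dihydroxyphenyl)-6-hydroxy-1-benzofuran-5-yl]-4-methylcyclohex-3-en-1-yl][2,4-dihydroxy-3-(3-methylbut-2-en-1-yl)phenyl]methanone (all-trans adduct)
Conditions: recombinant MaDA-3 (0.5 mol %), Tris–HCl buffer (20 mM, pH 8.0), 5% DMSO, 40 °C, 12 h, argon, dark; EtOAc extraction
Reagents that add atoms: none
Why: Enzyme-catalysed intermolecular Diels–Alder reaction ([4+2] cycloaddition), in which the exo-selective Diels–Alderase holds the s-cis diene 16 and the E-enone 7 so that the CH2 terminus of the diene bonds to the chalcone β-carbon and the aryl-bearing terminus to the α-carbon through the exo transition state on one enone face, setting all three stereocentres at once as (1R,2R,6S) with the aroyl group trans to both aryl groups as in the natural all-trans mulberry adducts; the uncatalysed reaction of the free polyphenols is negligible at this temperature, and the only extrapolation from the enzyme's known substrates is that the dienyl group sits on the benzofuran ring instead of the resorcinol ring.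

**Compound list**
1 | 1-(2,4-dihydroxyphenyl)ethan-1-one | CC(=O)c1ccc(O)cc1O | starting material
2 | 1-bromo-3-methylbut-2-ene (prenyl bromide) | CC(C)=CCBr | starting material
3 | 1-[2,4-dihydroxy-3-(3-methylbut-2-en-1-yl)phenyl]ethan-1-one | CC(=O)c1ccc(O)c(CC=C(C)C)c1O | intermediate
4 | 2,4-dihydroxybenzaldehyde | O=Cc1ccc(O)cc1O | starting material
5 | 2,4-bis(methoxymethoxy)benzaldehyde | COCOc1ccc(C=O)c(OCOC)c1 | intermediate
6 | (2E)-3-[2,4-bis(methoxymethoxy)phenyl]-1-[2,4-dihydroxy-3-(3-methylbut-2-en-1-yl)phenyl]prop-2-en-1-one | CC(C)=CCc1c(O)ccc(C(=O)/C=C/c2ccc(OCOC)cc2OCOC)c1O | intermediate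
7 | morachalcone A, (2E)-1-[2,4-dihydroxy-3-(3-methylbut-2-en-1-yl)phenyl]-3-(2,4-dihydroxyphenyl)prop-2-en-1-one | CC(C)=CCc1c(O)ccc(C(=O)/C=C/c2ccc(O)cc2O)c1O | intermediate
8 | 5-bromo-2-hydroxy-4-methoxybenzaldehyde | COc1cc(O)c(C=O)cc1Br | starting material
9 | diethyl [(3,5-dimethoxyphenyl)methyl]phosphonate | CCOP(=O)(Cc1cc(OC)cc(OC)c1)OCC | starting material
10 | 4-bromo-2-[(E)-2-(3,5-dimethoxyphenyl)ethenyl]-5-methoxyphenol | COc1cc(O)c(/C=C/c2cc(OC)cc(OC)c2)cc1Br | intermediate
11 | 5-bromo-2-(3,5-dimethoxyphenyl)-6-methoxy-1-benzofuran | COc1cc(-c2cc3cc(Br)c(OC)cc3o2)cc(OC)c1 | intermediate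
12 | 5-(5-bromo-6-hydroxy-1-benzofuran-2-yl)benzene-1,3-diol | Oc1cc(O)cc(-c2cc3cc(Br)c(O)cc3o2)c1 | intermediate
13 | 2-methylbut-1-en-3-yne | C=C(C)C#C | starting material
14 | pinacolborane (4,4,5,5-tetramethyl-1,3,2-dioxaborolane) | CC1(C)OBOC1(C)C | starting material
15 | 4,4,5,5-tetramethyl-2-[(1E)-3-methylbuta-1,3-dien-1-yl]-1,3,2-dioxaborolane | CC(=C)/C=C/B1OC(C)(C)C(C)(C)O1 | intermediate
16 | 5-{6-hydroxy-5-[(1E)-3-methylbuta-1,3-dien-1-yl]-1-benzofuran-2-yl}benzene-1,3-diol | CC(=C)/C=C/c1cc2cc(-c3cc(O)cc(O)c3)oc2cc1O | intermediate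
17 | [(1R,2R,6S)-6-(2,4-dihydroxyphenyl)-2-[2-(3,5-dihydroxyphenyl)-6-hydroxy-1-benzofuran-5-yl]-4-methylcyclohex-3-en-1-yl][2,4-dihydroxy-3-(3-methylbut-2-en-1-yl)phenyl]methanone | CC(C)=CCc1c(O)ccc(C(=O)[C@@H]2[C@@H](c3ccc(O)cc3O)CC(C)=C[C@H]2c2cc3cc(-c4cc(O)cc(O)c4)oc3cc2O)c1O | target

**Totals**
Total step count: 10.
Longest linear sequence: 5 steps (8 → 10 → 11 → 12 → 16 → 17; steps 5, 6, 7, 9, 10).

**Three steps most likely to fail, with fallbacks**

Step 10 (enzymatic cycloaddition; the enzyme may reject a diene carried on the benzofuran ring or lose exo control). The fallback sets out from 7 and 16 and comes back to the route at 17. It replaces the enzyme by a chiral boron Lewis acid acting on acetyl-protected partners. Compound 7 is acetylated with Ac2O (3.1 equiv) and pyridine at 0 °C, which leaves the chelated 2′-OH free and gives morachalcone A 2,4,4′-triacetate F1. Compound 16 is peracetylated (Ac2O, pyridine) to the diene triacetate F2. F1 and F2 are combined with the borate formed from B(OPh)3 and (S)-VANOL (3,3′-diphenyl-2,2′-bi-1-naphthol; 1.2 equiv each, THF, 4 Å sieves, rt). The 2′-phenol and ketone chelate boron, which activates the enone, and the biaryl ligand shields one face; this ligand class favours the exo transition state. The antipodal ligand is used if a pilot run gives the mirror-image adduct by chiral HPLC. After separation from the endo isomer this gives the exo-adduct hexaacetate F3, with the 2′-OH still free. K2CO3 in MeOH at 0 °C removes the six acetates and gives 17.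

Step 9 (Suzuki coupling on the free triphenol; slow oxidative addition and a labile dienyl phenol product). The fallback sets out from 12 and comes back at 16. It builds the diene in two stages on a silyl-protected core. Compound 12 is silylated (TBSCl, imidazole, DMF) to the tris(tert-butyldimethylsilyl) ether F4. Heck coupling of F4 with 2-methylbut-3-en-2-ol (Pd(OAc)2, P(o-tol)3, Et3N, DMF, 100 °C) gives the E-configured tertiary allylic alcohol F5. MsCl and Et3N (CH2Cl2, 0 °C → rt) dehydrate F5 towards a methyl group to give the silylated diene F6. Bu4NF buffered with AcOH (THF, 0 °C) then releases 16.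

Step 6 (oxidative cyclisation; over-oxidation of the electron-rich phenol by PhI(OAc)2). The fallback sets out from 10 and comes back at 11. It splits the oxidation into a selenium-mediated ring closure and a separate elimination. PhSeCl (CH2Cl2, −78 °C) forms a seleniranium ion on the stilbene, which the phenol opens anti at the carbon benzylic to the dimethoxyphenyl ring; this gives racemic trans-5-bromo-2-(3,5-dimethoxyphenyl)-6-methoxy-3-(phenylselanyl)-2,3-dihydro-1-benzofuran F7. H2O2 (THF, 0 °C → rt) oxidises F7 to the selenoxide, whose syn-elimination with the cis hydrogen at C2 gives the aromatic benzofuran 11.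

**Further compounds**
F1 | step 10 | (2E)-3-[2,4-bis(acetyloxy)phenyl]-1-[4-(acetyloxy)-2-hydroxy-3-(3-methylbut-2-en-1-yl)phenyl]prop-2-en-1-one (morachalcone A 2,4,4′-triacetate) | CC(C)=CCc1c(OC(C)=O)ccc(C(=O)/C=C/c2ccc(OC(C)=O)cc2OC(C)=O)c1O
F2 | step 10 | 5-{6-(acetyloxy)-5-[(1E)-3-methylbuta-1,3-dien-1-yl]-1-benzofuran-2-yl}-1,3-phenylene diacetate (diene triacetate) | CC(=C)/C=C/c1cc2cc(-c3cc(OC(C)=O)cc(OC(C)=O)c3)oc2cc1OC(C)=O
F3 | step 10 | hexaacetate of 17 with the 2′-OH free, (1R,2R,6S) (exo-adduct hexaacetate) | CC(C)=CCc1c(OC(C)=O)ccc(C(=O)[C@@H]2[C@@H](c3ccc(OC(C)=O)cc3OC(C)=O)CC(C)=C[C@H]2c2cc3cc(-c4cc(OC(C)=O)cc(OC(C)=O)c4)oc3cc2OC(C)=O)c1O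
F4 | step 9 | 5-bromo-2-[3,5-bis(tert-butyldimethylsilyloxy)phenyl]-6-(tert-butyldimethylsilyloxy)-1-benzofuran | CC(C)(C)[Si](C)(C)Oc1cc(O[Si](C)(C)C(C)(C)C)cc(-c2cc3cc(Br)c(O[Si](C)(C)C(C)(C)C)cc3o2)c1
F5 | step 9 | (3E)-4-{2-[3,5-bis(tert-butyldimethylsilyloxy)phenyl]-6-(tert-butyldimethylsilyloxy)-1-benzofuran-5-yl}-2-methylbut-3-en-2-ol | CC(C)(O)/C=C/c1cc2cc(-c3cc(O[Si](C)(C)C(C)(C)C)cc(O[Si](C)(C)C(C)(C)C)c3)oc2cc1O[Si](C)(C)C(C)(C)C
F6 | step 9 | 2-[3,5-bis(tert-butyldimethylsilyloxy)phenyl]-6-(tert-butyldimethylsilyloxy)-5-[(1E)-3-methylbuta-1,3-dien-1-yl]-1-benzofuran | CC(=C)/C=C/c1cc2cc(-c3cc(O[Si](C)(C)C(C)(C)C)cc(O[Si](C)(C)C(C)(C)C)c3)oc2cc1O[Si](C)(C)C(C)(C)C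
F7 | step 6 | trans-5-bromo-2-(3,5-dimethoxyphenyl)-6-methoxy-3-(phenylselanyl)-2,3-dihydro-1-benzofuran (racemic; one enantiomer drawn) | COc1cc2c(cc1Br)[C@@H]([Se]c1ccccc1)[C@H](c1cc(OC)cc(OC)c1)O2
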